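The route rests on the C9–C10 bond (labdane numbering), which joins two fully substituted carbons of carbocycle B (C5–C10). C9, the spiro atom shared with oxolane ring C, carries oxygen and can act as a nucleophilic tertiary radical. C10 lies beta to the C6 oxygen and can be an enone terminus. The precursor is a seco-B ketone that already holds rings A, C and D: the asymmetric conjugate adduct of commercial beta-damascone and a spirocyclic dihydrofuran made from (R)-malic acid. Hydrogen-atom transfer to its cyclic enol ether starts a 6-endo radical conjugate addition that closes ring B and sets C9, C10 and C5 in one operation.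

Key step: step 7

Remark on the chemistry: atoms are numbered as in labdanes. C1–C10 form the decalin, C11/C12 are the oxolane methylenes, C13 is the second spiro carbon and C14–C16 belong to ring D. C17 sits on C8, C18/C19 on C4 and C20 on C10. C15 of the methyl acetal series is carried as both epimers and written without configuration, because the last step erases it.

Step 1
Reactants: 1 (R)-malic acid; 2 pivalaldehyde
Product: 3 (2R,4R)-2-tert-butyl-5-oxo-1,3-dioxolane-4-acetic acid (cis)
Conditions: 2 (1.5 equiv), TsOH·H2O (cat.), H2SO4 (cat.), pentane, reflux, azeotropic water removal; recrystallisation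
Reagents that add atoms: pivalaldehyde 2, CC(C)(C)C=O
Why: Acid-catalysed acetalisation of the alpha-hydroxy acid unit gives the five-membered dioxolanone, and equilibration plus crystallisation should deliver the cis isomer, so the malic acid stereocentre sets the new acetal centre.

Step 2
Reactants: 3; 4 propargyl bromide
Product: 6 (2R,4R)-2-tert-butyl-5-oxo-4-(prop-2-yn-1-yl)-1,3-dioxolane-4-acetic acid, via dilithio enolate 5 (not isolated)
Conditions: LiN(SiMe3)2 (2.2 equiv), THF, −78 °C; 4 (1.5 equiv), −78 to −20 °C; 1 M HCl work-up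
Reagents that add atoms: propargyl bromide 4, C#CCBr
Why: This is an enolate alkylation under self-regeneration of stereocentres, in which the bromide attacks the trigonal carbon anti to the tert-butyl group, so the propargyl group takes the place of the former hydrogen and fixes the future C13 as R.

Step 3
Reactants: 6
Product: 8 (4R)-4-hydroxy-4-(prop-2-yn-1-yl)oxolan-2-one, via dihydroxy acid 7 (not isolated)
Conditions: LiBH4 (2 equiv), THF, 0 °C to rt; then 2 M HCl, rt
Reagents that add atoms: none
Why: In this chemoselective borohydride reduction the reagent first turns the acid into its inert carboxylate and then reduces the activated acylal carbonyl with loss of the pivalaldehyde unit, and acidification closes ring D by gamma-lactonisation without touching C13.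

Step 4
Reactants: 8
Product: 10 (3R)-5-methoxy-3-(prop-2-yn-1-yl)oxolan-3-ol (C5 epimers), via lactol 9 (not isolated)
Conditions: iBu2AlH (2.3 equiv), CH2Cl2, −78 °C; aq. KNa tartrate; crude in MeOH, PPTS (5 mol %), rt
Reagents that add atoms: methanol, CO
Why: Partial lactone reduction stops at the aluminium lactolate at low temperature, and mild Fischer glycosidation in methanol masks the later enol ether of ring D as a base-stable and radical-stable methyl acetal.

Step 5
Reactants: 10
Product: 11 (5R)-8-methoxy-1,7-dioxaspiro[4.4]non-2-ene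
Conditions: Mo(CO)6 (25 mol %), Et3N, Et2O, hν (350 nm), rt
Reagents that add atoms: none
Why: In this alkynol cycloisomerisation the terminal alkyne rearranges on photogenerated Et3N·Mo(CO)5 to a molybdenum vinylidene, the tertiary hydroxyl adds to its electrophilic carbon, and protodemetalation gives the endocyclic enol ether (formal 5-endo closure of ring C) with C13 unchanged.

Step 6
Reactants: 11; 12 (E)-beta-damascone
Product: 15 (3R)-3-[(5R)-8-methoxy-1,7-dioxaspiro[4.4]non-2-en-2-yl]-1-(2,6,6-trimethylcyclohex-1-en-1-yl)butan-1-one, via lithiated dihydrofuran 13 (not isolated), via lithium trimethoxyborate 14 (not isolated)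
Conditions: tBuLi (1.1 equiv), THF, −78 to 0 °C; B(OMe)3 (1.2 equiv), −78 °C to rt; then 12 (1.5 equiv), Rh(acac)(C2H4)2 (3 mol %), (S)-BINAP (3.3 mol %), dioxane/H2O 10:1, 80–100 °C
Reagents that add atoms: beta-damascone 12, C/C=C/C(=O)C1=C(C)CCCC1(C)C (tBuLi and B(OMe)3, COB(OC)OC, enter only 13 and 14)
Why: After alpha-lithiation of the cyclic enol ether and borate formation, the alkenylrhodium species of a Hayashi–Miyaura asymmetric 1,4-addition reaches only the unhindered crotonyl terminus C8 (C10 is tetrasubstituted), and (S)-BINAP, which directs attack to the alpha-si face of (E)-crotonyl acceptors, should set C8 as R independently of remote C13.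

Step 7
Reactants: 15
Product: 18 (13R)-15-methoxy-9α,13:15,16-diepoxylabdan-6-one, via C9 radical 16 (not isolated), via C5 radical 17 (not isolated)
Conditions: Fe(acac)3 (30 mol %), PhSiH3 (2.5 equiv), Na2HPO4 (1 equiv), degassed EtOH, 0.02 M, 60 °C; then K2CO3 (cat.), MeOH, rt
Reagents that add atoms: none
Why: An iron hydride formed from Fe(acac)3 and PhSiH3 transfers a hydrogen atom to C11 of the electron-rich trisubstituted enol ether to give the tertiary alpha-oxy radical 16 at C9, which adds to the enone terminus C10 to give the alpha-keto radical 17, and reduction by divalent iron followed by protonation by ethanol gives ketone 18. The closest known reaction type is the hydrogen-atom-transfer-initiated reductive coupling (Giese addition) of heteroatom-substituted donor olefins with enones, used here intramolecularly. Ring B closes in the 6-endo-trig mode, because the 5-exo alternative would attack the alpha-carbon C5 next to quaternary C4 and is disfavoured both by polarity (a nucleophilic radical seeks the beta-carbon) and by congestion. C10 is controlled by C8, since the chair-like transition state keeps the C8 methyl equatorial and the other chair would place it syn-axial to C20; C9 is controlled within the same chair, where the ring oxygen takes the axial site anti to C20 and close to C7 while the bulkier C11 methylene takes the equatorial site beside H8. C5 is protonated on the alpha face opposite axial C20 and, being alpha to the ketone, is corrected to the trans-decalin by K2CO3/MeOH. The step needs hydrogen-atom transfer to the enol ether only, which is secured because the sole other olefin is the electron-poor tetrasubstituted enone, ring D is masked as an acetal, Na2HPO4 suppresses solvolysis, and the low stationary hydride concentration leaves time for bond formation between two fully substituted carbons.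

Step 8
Reactants: 18
Product: 20 (13R)-6β-acetoxy-15-methoxy-9α,13:15,16-diepoxylabdane, via lithium alkoxide 19 (not isolated)
Conditions: LiEt3BH (1.5 equiv), THF, −78 to 0 °C; then Ac2O (5 equiv), DMAP (0.2 equiv), 0 °C to rt
Reagents that add atoms: acetic anhydride, CC(=O)OC(C)=O
Why: In this ketone hydride reduction with in situ O-acylation the beta face of C6 is blocked by the syn-axial methyl groups on C4 and C10, so hydride arrives from the alpha face and sets the axial 6β oxygen (6R), and the preformed lithium alkoxide is acetylated more readily than the hindered neutral alcohol.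

Step 9
Reactants: 20
Product: 22 (13R)-6β-acetoxy-9α,13:15,16-diepoxylabd-14-ene (target CNP0242014.1), via oxocarbenium triflate 21 (not isolated)
Conditions: Me3SiOTf (1.15 equiv), iPr2NEt (1.5 equiv), CH2Cl2, −20 °C to rt; aq. NaHCO3
Reagents that add atoms: none
Why: In this silyl triflate/amine elimination of an acetal to an enol ether, Me3SiOTf ionises the only acetal to the C15 oxocarbenium ion and iPr2NEt removes a C14 proton, giving the 2,3-dihydrofuran in an aprotic, amine-buffered medium that should spare the acid-labile 9,13-ether and creates no stereocentre.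

Compound list
1 | (R)-malic acid | OC(=O)C[C@@H](O)C(=O)O | starting material
2 | pivalaldehyde | CC(C)(C)C=O | starting material
3 | (2R,4R)-2-tert-butyl-5-oxo-1,3-dioxolane-4-acetic acid | CC(C)(C)[C@@H]1O[C@H](CC(=O)O)C(=O)O1 | intermediate
4 | propargyl bromide | C#CCBr | starting material
5 | dilithium enolate-carboxylate of 3 | [Li+].[Li+].CC(C)(C)[C@@H]1OC(CC(=O)[O-])=C([O-])O1 | intermediate
6 | (2R,4R)-2-tert-butyl-5-oxo-4-(prop-2-yn-1-yl)-1,3-dioxolane-4-acetic acid | CC(C)(C)[C@@H]1O[C@](CC#C)(CC(=O)O)C(=O)O1 | intermediate
7 | (3R)-3-hydroxy-3-(hydroxymethyl)hex-5-ynoic acid | C#CC[C@](O)(CO)CC(=O)O | intermediate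
8 | (4R)-4-hydroxy-4-(prop-2-yn-1-yl)oxolan-2-one | C#CC[C@@]1(O)CC(=O)OC1 | intermediate
9 | (4R)-4-(prop-2-yn-1-yl)oxolane-2,4-diol (lactol, C2 epimers) | C#CC[C@@]1(O)CC(O)OC1 | intermediate
10 | (3R)-5-methoxy-3-(prop-2-yn-1-yl)oxolan-3-ol (C5 epimers) | C#CC[C@@]1(O)CC(OC)OC1 | intermediate
11 | (5R)-8-methoxy-1,7-dioxaspiro[4.4]non-2-ene | COC1C[C@]2(CC=CO2)CO1 | intermediate
12 | (E)-beta-damascone | C/C=C/C(=O)C1=C(C)CCCC1(C)C | starting material
13 | (5R)-2-lithio-8-methoxy-1,7-dioxaspiro[4.4]non-2-ene | [Li]C1=CC[C@]2(CC(OC)OC2)O1 | intermediate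
14 | lithium trimethoxy[(5R)-8-methoxy-1,7-dioxaspiro[4.4]non-2-en-2-yl]borate | [Li+].CO[B-](OC)(OC)C1=CC[C@]2(CC(OC)OC2)O1 | intermediate
15 | (3R)-3-[(5R)-8-methoxy-1,7-dioxaspiro[4.4]non-2-en-2-yl]-1-(2,6,6-trimethylcyclohex-1-en-1-yl)butan-1-one | CC1=C(C(=O)C[C@@H](C)C2=CC[C@]3(CC(OC)OC3)O2)C(C)(C)CCC1 | intermediate
16 | tertiary alpha-oxy radical at C9 derived from 15 | CC1=C(C(=O)C[C@@H](C)[C]2CC[C@]3(CC(OC)OC3)O2)C(C)(C)CCC1 | intermediate
17 | ring-closed alpha-keto radical at C5 | O=C1C[C@@H](C)[C@]2(CC[C@]3(CC(OC)OC3)O2)[C@@]2(C)CCCC(C)(C)[C]12 | intermediate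
18 | (5S,8R,9R,10S,13R)-15-methoxy-9α,13:15,16-diepoxylabdan-6-one | O=C1C[C@@H](C)[C@]2(CC[C@]3(CC(OC)OC3)O2)[C@@]2(C)CCCC(C)(C)[C@H]12 | intermediate
19 | lithium 6β-alkoxide of reduced 18 | [Li+].[O-][C@@H]1C[C@@H](C)[C@]2(CC[C@]3(CC(OC)OC3)O2)[C@@]2(C)CCCC(C)(C)[C@H]12 | intermediate
20 | (13R)-6β-acetoxy-15-methoxy-9α,13:15,16-diepoxylabdane | CC(=O)O[C@@H]1C[C@@H](C)[C@]2(CC[C@]3(CC(OC)OC3)O2)[C@@]2(C)CCCC(C)(C)[C@H]12 | intermediate
21 | C15 oxocarbenium triflate derived from 20 | CC(=O)O[C@@H]1C[C@@H](C)[C@]2(CC[C@]3(CC=[O+]C3)O2)[C@@]2(C)CCCC(C)(C)[C@H]12.[O-]S(=O)(=O)C(F)(F)F | intermediate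
22 | (5S,6R,8R,9R,10S,13R)-6β-acetoxy-9α,13:15,16-diepoxylabd-14-ene | CC(=O)O[C@@H]1C[C@@H](C)[C@]2(CC[C@]3(C=COC3)O2)[C@@]2(C)CCCC(C)(C)[C@H]12 | target

Total step count: 9. Longest linear sequence: 9 steps (1 to 22). Beta-damascone enters as purchased.

Steps most likely to fail

Step 7. Bond formation between two fully substituted carbons onto a twisted enone may be slow. Premature hydrogen delivery to the C9 radical, solvolysis of the enol ether, or poor facial selectivity at C9 could then take over.
- The fallback sets out from 15 and reaches the same radical by group abstraction rather than hydrogen-atom transfer.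
- Markovnikov addition of PhSH (PPTS cat., CH2Cl2, −20 °C) across the enol ether would give the C9 phenylthio ketal F1.
- Syringe-pump addition of Bu3SnH/AIBN in refluxing benzene at high dilution would generate 16 under conditions where the hydrogen-donor concentration is set by the addition rate.
- After K2CO3/MeOH equilibration at C5 the route is rejoined at 18.

Step 6. Protodeboronation of the alpha-alkoxyalkenyl borate may outrun transmetallation to rhodium, and facial selectivity on the bulky ketone may erode.
- The fallback sets out from 11 and moves stereocontrol from the catalyst to an auxiliary.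
- (S)-4-Phenyloxazolidin-2-one is acylated (nBuLi, (E)-crotonyl chloride) to (S)-3-[(E)-but-2-enoyl]-4-phenyloxazolidin-2-one F2.
- Lithiated 13, transmetallated in situ with MgBr2·OEt2 and CuBr·SMe2, adds to the chelated s-cis imide anti to the phenyl group to give the (3R)-imide adduct F3.
- MeNH(OMe)·HCl/iPrMgCl converts this into the N-methoxy-N-methylamide F4.
- Separately, commercial 2,2,6-trimethylcyclohexanone is condensed with 2,4,6-triisopropylbenzenesulfonyl hydrazide to the trisylhydrazone F5. A Shapiro reaction (nBuLi, THF/TMEDA) turns this into 2,6,6-trimethylcyclohex-1-enyllithium F6.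
- Acylation of F6 by F4 rejoins the route at 15.

Step 9. Excess silyl triflate could activate the hindered 9,13-ether once the enol ether is in place, leading to ring opening and aromatisation of ring D. Incomplete deprotonation is also possible.
- The fallback sets out from 20 and avoids a strong Lewis acid.
- Hydrolysis (AcOH/THF/H2O, 40 °C) would give the 15-lactol F7.
- MsCl/Et3N (CH2Cl2, −20 °C to reflux) would convert this through the anomeric mesylate F8 by base-mediated elimination into 22. C6 is already acetylated, so no hydroxyl competes.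

Further compounds
F1 | step 7 | (3R)-3-[(5R)-8-methoxy-2-(phenylsulfanyl)-1,7-dioxaspiro[4.4]nonan-2-yl]-1-(2,6,6-trimethylcyclohex-1-en-1-yl)butan-1-one | CC1=C(C(=O)C[C@@H](C)C2(Sc3ccccc3)CC[C@]4(CC(OC)OC4)O2)C(C)(C)CCC1
F2 | step 6 | (S)-3-[(E)-but-2-enoyl]-4-phenyloxazolidin-2-one | C/C=C/C(=O)N1[C@@H](c2ccccc2)COC1=O
F3 | step 6 | (S)-3-{(3R)-3-[(5R)-8-methoxy-1,7-dioxaspiro[4.4]non-2-en-2-yl]butanoyl}-4-phenyloxazolidin-2-one | C[C@H](CC(=O)N1[C@@H](c2ccccc2)COC1=O)C3=CC[C@]4(CC(OC)OC4)O3
F4 | step 6 | (3R)-N-methoxy-3-[(5R)-8-methoxy-1,7-dioxaspiro[4.4]non-2-en-2-yl]-N-methylbutanamide | C[C@H](CC(=O)N(C)OC)C1=CC[C@]2(CC(OC)OC2)O1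
F5 | step 6 | 2,2,6-trimethylcyclohexanone 2,4,6-triisopropylbenzenesulfonylhydrazone | CC1CCCC(C)(C)C1=NNS(=O)(=O)c1c(C(C)C)cc(C(C)C)cc1C(C)C
F6 | step 6 | 2,6,6-trimethylcyclohex-1-enyllithium | [Li]C1=C(C)CCCC1(C)C
F7 | step 9 | (13R)-6β-acetoxy-9α,13:15,16-diepoxylabdan-15-ol (lactol) | CC(=O)O[C@@H]1C[C@@H](C)[C@]2(CC[C@]3(CC(O)OC3)O2)[C@@]2(C)CCCC(C)(C)[C@H]12
F8 | step 9 | (13R)-6β-acetoxy-9α,13:15,16-diepoxylabdan-15-yl methanesulfonate | CC(=O)O[C@@H]1C[C@@H](C)[C@]2(CC[C@]3(CC(OS(C)(=O)=O)OC3)O2)[C@@]2(C)CCCC(C)(C)[C@H]12
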